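The plan rests on cutting the C5–C10 ring-fusion bond of the eudesmane, the bond that joins the quaternary C10 to the tetrasubstituted C4=C5 alkene at the junction of rings A and B. This leads back to a ten-membered (1(10)E,4E)-germacradiene that already carries the C3 propanoate, the C7 acrylate and the C8 acetate. In the forward direction one acid treatment protonates C1, joins C5 to C10 across the ring and returns the C4=C5 alkene by loss of H5, so both six-membered rings and the C10 stereocenter arise together. The germacradiene comes from two alkyne-derived E-alkene fragments, closed at C7–C8 by a chromium Barbier reaction.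

Key step: step 18

Remark: eudesmane numbering (C1–C15) is used for all intermediates; the target is taken as 3S,7R,8R,10R (3β-propanoate, 7β side chain, 8β-acetate, 10β-methyl), and both acyl groups are in place before the key step because a free C3 hydroxyl would invite a hydride shift to the C4 cation and a free C8 hydroxyl would lactonise onto C12.

Step 1
Reactants: 1 but-3-yn-1-ol
Product: 2 tert-butyl(but-3-yn-1-yloxy)dimethylsilane
Conditions: TBSCl, imidazole, CH2Cl2, 0 °C → rt
Reagents that add atoms: tert-butyldimethylsilyl chloride, CC(C)(C)[Si](C)(C)Cl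
Why: Imidazole-promoted silylation of a primary alcohol is routine, and the TBS ether withstands Me3Al, the alanate, the chromium reagents and the borane until its planned removal in step 14.

Step 2
Reactants: 2 tert-butyl(but-3-yn-1-yloxy)dimethylsilane; 3 oxirane
Product: 6 (E)-6-[(tert-butyldimethylsilyl)oxy]-4-methylhex-3-en-1-ol, via alkenylalane 4 (not isolated), via lithium alkenylalanate 5 (not isolated)
Conditions: Me3Al, Cp2ZrCl2 (cat.), CH2Cl2, rt; volatiles removed; n-BuLi, hexane–THF, −78 °C; oxirane, −78 → 0 °C; aq. NH4Cl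
Reagents that add atoms: trimethylaluminium, C[Al](C)C
Why: Negishi carboalumination adds methyl and aluminium syn across the terminal alkyne with aluminium on the terminal carbon, which fixes the E geometry of the later C1=C10 alkene, and the lithium alkenylalanate formed with n-BuLi opens oxirane with retention at the alkenyl carbon (alkenylalanate epoxide opening).

Step 3
Reactants: 6 (E)-6-[(tert-butyldimethylsilyl)oxy]-4-methylhex-3-en-1-ol
Product: 7 (E)-6-[(tert-butyldimethylsilyl)oxy]-4-methylhex-3-enal
Conditions: Dess–Martin periodinane, NaHCO3, CH2Cl2, 0 °C; used at once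
Reagents that add atoms: none
Why: Dess–Martin oxidation under bicarbonate buffer is neutral enough to give the β,γ-unsaturated aldehyde without migration of the trisubstituted alkene, provided the aldehyde is used at once.

Step 4
Reactants: 8 pent-3-yn-1-ol
Product: 9 4-methoxybenzyl pent-3-yn-1-yl ether
Conditions: NaH, 4-methoxybenzyl chloride, Bu4NI (cat.), THF, 0 °C → rt
Reagents that add atoms: 4-methoxybenzyl chloride, COc1ccc(CCl)cc1
Why: Williamson etherification gives a PMB ether that is inert to the organometallic steps and orthogonal to the TBS ether.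

Step 5
Reactants: 9 4-methoxybenzyl pent-3-yn-1-yl ether
Product: 11 (E)-4-iodopent-3-en-1-yl 4-methoxybenzyl ether, via alkenylzirconocene chloride 10 (not isolated)
Conditions: Cp2Zr(H)Cl (excess), THF, 50 °C; I2, 0 °C
Reagents that add atoms: iodine, [I][I]
Why: Schwartz hydrozirconation is a syn addition that, with excess reagent and warming, settles zirconium on the less hindered methyl-bearing alkyne carbon, and iodinolysis with retention gives the E iodide (a minor regioisomer should be removable by chromatography).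

Step 6
Reactants: 7 (E)-6-[(tert-butyldimethylsilyl)oxy]-4-methylhex-3-enal; 11 (E)-4-iodopent-3-en-1-yl 4-methoxybenzyl ether
Product: 13 (3E,7E)-1-[(tert-butyldimethylsilyl)oxy]-10-[(4-methoxybenzyl)oxy]-3,7-dimethyldeca-3,7-dien-6-ol (racemic at C6 which is eudesmane C3), via alkenylchromium dichloride 12 (not isolated)
Conditions: CrCl2 (4 equiv), NiCl2 (cat.), DMSO, rt
Reagents that add atoms: none
Why: The Nozaki–Hiyama–Kishi reaction forms the alkenylchromium through nickel catalysis and adds it to the aldehyde under non-basic conditions, so the enolisable β,γ-unsaturated aldehyde is not deprotonated and the alkene geometry is retained, and the C3 carbinol is deliberately left racemic because it is reset in steps 7 and 8.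

Step 7
Reactants: 13 (3E,7E)-1-[(tert-butyldimethylsilyl)oxy]-10-[(4-methoxybenzyl)oxy]-3,7-dimethyldeca-3,7-dien-6-ol
Product: 14 (3E,7E)-1-[(tert-butyldimethylsilyl)oxy]-10-[(4-methoxybenzyl)oxy]-3,7-dimethyldeca-3,7-dien-6-one
Conditions: Dess–Martin periodinane, NaHCO3, CH2Cl2, 0 °C
Reagents that add atoms: none
Why: Buffered Dess–Martin oxidation converts the allylic alcohol into the enone without moving the skipped 1(10)-alkene into conjugation.

Step 8
Reactants: 14 (3E,7E)-1-[(tert-butyldimethylsilyl)oxy]-10-[(4-methoxybenzyl)oxy]-3,7-dimethyldeca-3,7-dien-6-one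
Product: 15 (3E,6S,7E)-1-[(tert-butyldimethylsilyl)oxy]-10-[(4-methoxybenzyl)oxy]-3,7-dimethyldeca-3,7-dien-6-ol
Conditions: (R)-2-methyl-CBS-oxazaborolidine (0.5 equiv), catecholborane, toluene, −78 °C
Reagents that add atoms: none
Why: In the Corey–Bakshi–Shibata reduction the 2-methylalkenyl group acts as the large ketone substituent and the CH2 group as the small one, so the (R)-catalyst should deliver hydride to the face that gives the 3S allylic alcohol, while catecholborane at −78 °C leaves the trisubstituted alkenes untouched.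

Step 9
Reactants: 15 (3E,6S,7E)-1-[(tert-butyldimethylsilyl)oxy]-10-[(4-methoxybenzyl)oxy]-3,7-dimethyldeca-3,7-dien-6-ol
Product: 16 (3E,6S,7E)-1-[(tert-butyldimethylsilyl)oxy]-10-[(4-methoxybenzyl)oxy]-3,7-dimethyldeca-3,7-dien-6-yl propanoate
Conditions: (EtCO)2O, Et3N, DMAP (cat.), CH2Cl2, 0 °C
Reagents that add atoms: propanoic anhydride, CCC(=O)OC(=O)CC
Why: DMAP-catalysed acylation of the secondary allylic alcohol installs the final C3 propanoate without touching the stereocenter.

Step 10
Reactants: 16 (3E,6S,7E)-1-[(tert-butyldimethylsilyl)oxy]-10-[(4-methoxybenzyl)oxy]-3,7-dimethyldeca-3,7-dien-6-yl propanoate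
Product: 17 (3E,6S,7E)-1-[(tert-butyldimethylsilyl)oxy]-10-hydroxy-3,7-dimethyldeca-3,7-dien-6-yl propanoate
Conditions: DDQ, CH2Cl2–pH 7 buffer, 0 °C
Reagents that add atoms: none
Why: DDQ oxidises the electron-rich 4-methoxybenzyl ether through a benzylic cation that water hydrolyses, leaving the TBS ether, the allylic ester and the alkenes intact.

Step 11
Reactants: 17 (3E,6S,7E)-1-[(tert-butyldimethylsilyl)oxy]-10-hydroxy-3,7-dimethyldeca-3,7-dien-6-yl propanoate
Product: 18 (3E,6S,7E)-1-[(tert-butyldimethylsilyl)oxy]-3,7-dimethyl-10-oxodeca-3,7-dien-6-yl propanoate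
Conditions: Dess–Martin periodinane, NaHCO3, CH2Cl2, 0 °C; used at once
Reagents that add atoms: none
Why: Buffered Dess–Martin oxidation gives the β,γ-unsaturated C7 aldehyde, which is taken on without storage.

Step 12
Reactants: 18 (3E,6S,7E)-1-[(tert-butyldimethylsilyl)oxy]-3,7-dimethyl-10-oxodeca-3,7-dien-6-yl propanoate; 19 methyl acrylate
Product: 20 methyl (5E,7S,9E)-12-[(tert-butyldimethylsilyl)oxy]-3-hydroxy-6,10-dimethyl-2-methylidene-7-(propanoyloxy)dodeca-5,9-dienoate (both C3 epimers; C3 is eudesmane C7)
Conditions: DABCO (1 equiv), 1,4-dioxane–H2O (1:1), rt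
Reagents that add atoms: none
Why: In the Morita–Baylis–Hillman reaction DABCO adds to methyl acrylate, the resulting enolate adds to the aldehyde and amine loss regenerates the acrylate, and the C7 carbinol may form as a mixture because it becomes sp2 in step 13.

Step 13
Reactants: 20 methyl (5E,7S,9E)-12-[(tert-butyldimethylsilyl)oxy]-3-hydroxy-6,10-dimethyl-2-methylidene-7-(propanoyloxy)dodeca-5,9-dienoate
Product: 21 methyl (2Z,5E,7S,9E)-2-(bromomethyl)-12-[(tert-butyldimethylsilyl)oxy]-6,10-dimethyl-7-(propanoyloxy)dodeca-2,5,9-trienoate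
Conditions: NBS, Me2S, CH2Cl2, 0 °C → rt
Reagents that add atoms: N-bromosuccinimide, O=C1CCC(=O)N1Br
Why: The bromosulfonium salt from NBS and Me2S activates the Baylis–Hillman alcohol and bromide attacks the methylene terminus in an SN2′ sense, which gives the rearranged primary allylic bromide as the more stable Z enoate (chain cis to CH2Br).

Step 14
Reactants: 21 methyl (2Z,5E,7S,9E)-2-(bromomethyl)-12-[(tert-butyldimethylsilyl)oxy]-6,10-dimethyl-7-(propanoyloxy)dodeca-2,5,9-trienoate
Product: 22 methyl (2Z,5E,7S,9E)-2-(bromomethyl)-12-hydroxy-6,10-dimethyl-7-(propanoyloxy)dodeca-2,5,9-trienoate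
Conditions: aq. HF (48%), MeCN, 0 °C
Reagents that add atoms: none
Why: Aqueous HF cleaves the primary silyl ether under acidic, amine-free conditions, so the reactive allylic bromide and the esters are not attacked.

Step 15
Reactants: 22 methyl (2Z,5E,7S,9E)-2-(bromomethyl)-12-hydroxy-6,10-dimethyl-7-(propanoyloxy)dodeca-2,5,9-trienoate
Product: 23 methyl (2Z,5E,7S,9E)-2-(bromomethyl)-6,10-dimethyl-12-oxo-7-(propanoyloxy)dodeca-2,5,9-trienoate
Conditions: Dess–Martin periodinane, NaHCO3, CH2Cl2, 0 °C; used at once
Reagents that add atoms: none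
Why: Dess–Martin oxidation is compatible with the allylic bromide and gives the β,γ-unsaturated C8 aldehyde for immediate ring closure.

Step 16
Reactants: 23 methyl (2Z,5E,7S,9E)-2-(bromomethyl)-6,10-dimethyl-12-oxo-7-(propanoyloxy)dodeca-2,5,9-trienoate
Product: 25 methyl (3S,7R,8R)-8-hydroxy-3-propanoyloxy-(1(10)E,4E)-germacra-1(10),4,11(13)-trien-12-oate (8β-hydroxy and 3β-propanoyloxy), via allylchromium dichloride 24 (not isolated)
Conditions: CrCl2 (6 equiv), THF, syringe-pump addition to 2 mM, rt; pH 7 buffer, 0 °C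
Reagents that add atoms: none
Why: In this intramolecular Nozaki–Hiyama-type chromium Barbier allylation under high dilution CrCl2 turns the bromide into a 2-(methoxycarbonyl)allylchromium that adds through C7 to the C8 aldehyde in a chair six-membered transition state, where the chain cis to CH2Cr sits axial and gives the 7,8-syn pair, and the crossed fold of the forming ten-membered ring that keeps the C3 propanoate and the C7 acrylate unit pseudo-equatorial should select the 7R,8R face.

Step 17
Reactants: 25 methyl (3S,7R,8R)-8-hydroxy-3-propanoyloxy-(1(10)E,4E)-germacra-1(10),4,11(13)-trien-12-oate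
Product: 26 methyl 8β-acetoxy-3β-propanoyloxy-(1(10)E,4E)-germacra-1(10),4,11(13)-trien-12-oate (3S,7R,8R)
Conditions: Ac2O, Et3N, DMAP (cat.), CH2Cl2, 0 °C
Reagents that add atoms: acetic anhydride, CC(=O)OC(C)=O
Why: DMAP-catalysed acetylation at 0 °C caps the 8β-hydroxyl before it can lactonise onto the C12 ester, and the low temperature avoids Cope rearrangement of the 1,5-diene.

Step 18
Reactants: 26 methyl 8β-acetoxy-3β-propanoyloxy-(1(10)E,4E)-germacra-1(10),4,11(13)-trien-12-oate
Product: 28 methyl 8β-acetoxy-3β-propanoyloxyeudesma-4,11(13)-dien-12-oate (3S,7R,8R,10R target), via eudesm-4-yl cation 27 (not isolated)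
Conditions: TsOH (anhydrous, 0.3 equiv), 4 Å MS, CH2Cl2, 0 °C → rt, held until the alkene isomers have converged
Reagents that add atoms: none
Why: The sulfonic acid protonates C1 of the electron-richer 1(10)-alkene (the 4,5-alkene is deactivated by the allylic propanoate and the 11(13)-alkene by its ester), the tertiary C10 cation is captured across the ring by C5, and the resulting tertiary C4 cation 27 loses H5 to give the tetrasubstituted C4=C5 alkene. The closest known reaction type is the acid-induced transannular cyclization of germacra-1(10),4-dienes to eudesmanes. The single new C5–C10 bond closes ring A in 6-endo mode and ring B in 6-exo mode with respect to the attacking 4,5-alkene. The new stereocenter C10 is set by the crossed chair–chair fold of the ten-membered ring in which the C3 propanoate and the C7 side chain are both pseudo-equatorial, so C14 ends on the face of the C7 and C8 substituents (10R) although the C8 acetate must then stand pseudo-axial. The step needs proton loss from C5 and not from C15 or C3: loss from C3 would give an enol ester and is disfavoured, the 4(15)-isomer is returned by the acid to the same cation and should drain into the more stable tetrasubstituted alkene, and anhydrous conditions keep any acyloxonium bridging from the C3 ester reversible.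

Compound list
1 | but-3-yn-1-ol | C#CCCO | starting material
2 | tert-butyl(but-3-yn-1-yloxy)dimethylsilane | C#CCCO[Si](C)(C)C(C)(C)C | intermediate
3 | oxirane | C1CO1 | starting material
4 | (E)-{4-[(tert-butyldimethylsilyl)oxy]-2-methylbut-1-en-1-yl}dimethylaluminium | C[Al](C)/C=C(C)/CCO[Si](C)(C)C(C)(C)C | intermediate
5 | lithium butyl{(E)-4-[(tert-butyldimethylsilyl)oxy]-2-methylbut-1-en-1-yl}dimethylaluminate | [Li+].CCCC[Al-](C)(C)/C=C(C)/CCO[Si](C)(C)C(C)(C)C | intermediate
6 | (E)-6-[(tert-butyldimethylsilyl)oxy]-4-methylhex-3-en-1-ol | OCC/C=C(C)/CCO[Si](C)(C)C(C)(C)C | intermediate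
7 | (E)-6-[(tert-butyldimethylsilyl)oxy]-4-methylhex-3-enal | O=CC/C=C(C)/CCO[Si](C)(C)C(C)(C)C | intermediate
8 | pent-3-yn-1-ol | CC#CCCO | starting material
9 | 4-methoxybenzyl pent-3-yn-1-yl ether | CC#CCCOCc1ccc(OC)cc1 | intermediate
10 | chlorobis(cyclopentadienyl){(E)-5-[(4-methoxybenzyl)oxy]pent-2-en-2-yl}zirconium | Cl[Zr](C1C=CC=C1)(C1C=CC=C1)/C(C)=C/CCOCc1ccc(OC)cc1 | intermediate
11 | (E)-4-iodopent-3-en-1-yl 4-methoxybenzyl ether | I/C(C)=C/CCOCc1ccc(OC)cc1 | intermediate
12 | dichloro{(E)-5-[(4-methoxybenzyl)oxy]pent-2-en-2-yl}chromium | Cl[Cr](Cl)/C(C)=C/CCOCc1ccc(OC)cc1 | intermediate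
13 | (3E,7E)-1-[(tert-butyldimethylsilyl)oxy]-10-[(4-methoxybenzyl)oxy]-3,7-dimethyldeca-3,7-dien-6-ol (racemic) | CC(C)(C)[Si](C)(C)OCC/C(C)=C/CC(O)/C(C)=C/CCOCc1ccc(OC)cc1 | intermediate
14 | (3E,7E)-1-[(tert-butyldimethylsilyl)oxy]-10-[(4-methoxybenzyl)oxy]-3,7-dimethyldeca-3,7-dien-6-one | CC(C)(C)[Si](C)(C)OCC/C(C)=C/CC(=O)/C(C)=C/CCOCc1ccc(OC)cc1 | intermediate
15 | (3E,6S,7E)-1-[(tert-butyldimethylsilyl)oxy]-10-[(4-methoxybenzyl)oxy]-3,7-dimethyldeca-3,7-dien-6-ol | CC(C)(C)[Si](C)(C)OCC/C(C)=C/C[C@H](O)/C(C)=C/CCOCc1ccc(OC)cc1 | intermediate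
16 | (3E,6S,7E)-1-[(tert-butyldimethylsilyl)oxy]-10-[(4-methoxybenzyl)oxy]-3,7-dimethyldeca-3,7-dien-6-yl propanoate | CC(C)(C)[Si](C)(C)OCC/C(C)=C/C[C@H](OC(=O)CC)/C(C)=C/CCOCc1ccc(OC)cc1 | intermediate
17 | (3E,6S,7E)-1-[(tert-butyldimethylsilyl)oxy]-10-hydroxy-3,7-dimethyldeca-3,7-dien-6-yl propanoate | CC(C)(C)[Si](C)(C)OCC/C(C)=C/C[C@H](OC(=O)CC)/C(C)=C/CCO | intermediate
18 | (3E,6S,7E)-1-[(tert-butyldimethylsilyl)oxy]-3,7-dimethyl-10-oxodeca-3,7-dien-6-yl propanoate | CC(C)(C)[Si](C)(C)OCC/C(C)=C/C[C@H](OC(=O)CC)/C(C)=C/CC=O | intermediate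
19 | methyl acrylate | C=CC(=O)OC | starting material
20 | methyl (5E,7S,9E)-12-[(tert-butyldimethylsilyl)oxy]-3-hydroxy-6,10-dimethyl-2-methylidene-7-(propanoyloxy)dodeca-5,9-dienoate (both C3 epimers) | CC(C)(C)[Si](C)(C)OCC/C(C)=C/C[C@H](OC(=O)CC)/C(C)=C/CC(O)C(=C)C(=O)OC | intermediate
21 | methyl (2Z,5E,7S,9E)-2-(bromomethyl)-12-[(tert-butyldimethylsilyl)oxy]-6,10-dimethyl-7-(propanoyloxy)dodeca-2,5,9-trienoate | CC(C)(C)[Si](C)(C)OCC/C(C)=C/C[C@H](OC(=O)CC)/C(C)=C/C/C=C(\CBr)C(=O)OC | intermediate
22 | methyl (2Z,5E,7S,9E)-2-(bromomethyl)-12-hydroxy-6,10-dimethyl-7-(propanoyloxy)dodeca-2,5,9-trienoate | OCC/C(C)=C/C[C@H](OC(=O)CC)/C(C)=C/C/C=C(\CBr)C(=O)OC | intermediate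
23 | methyl (2Z,5E,7S,9E)-2-(bromomethyl)-6,10-dimethyl-12-oxo-7-(propanoyloxy)dodeca-2,5,9-trienoate | O=CC/C(C)=C/C[C@H](OC(=O)CC)/C(C)=C/C/C=C(\CBr)C(=O)OC | intermediate
24 | allylchromium dichloride from 23 (CrCl2 on C13, chain cis to CH2Cr) | O=CC/C(C)=C/C[C@H](OC(=O)CC)/C(C)=C/C/C=C(\C[Cr](Cl)Cl)C(=O)OC | intermediate
25 | methyl (3S,7R,8R)-8-hydroxy-3-propanoyloxy-(1(10)E,4E)-germacra-1(10),4,11(13)-trien-12-oate | C=C(C(=O)OC)[C@H]1C/C=C(C)/[C@@H](OC(=O)CC)C/C=C(C)/C[C@H]1O | intermediate
26 | methyl 8β-acetoxy-3β-propanoyloxy-(1(10)E,4E)-germacra-1(10),4,11(13)-trien-12-oate (3S,7R,8R) | C=C(C(=O)OC)[C@H]1C/C=C(C)/[C@@H](OC(=O)CC)C/C=C(C)/C[C@H]1OC(C)=O | intermediate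
27 | 8β-acetoxy-12-methoxy-12-oxo-3β-propanoyloxy-5αH-eudesm-11(13)-en-4-yl cation, tosylate ion pair | C=C(C(=O)OC)[C@H]1C[C@H]2[C+](C)[C@@H](OC(=O)CC)CC[C@]2(C)C[C@H]1OC(C)=O.Cc1ccc(cc1)S(=O)(=O)[O-] | intermediate
28 | methyl 8β-acetoxy-3β-propanoyloxyeudesma-4,11(13)-dien-12-oate (3S,7R,8R,10R) | C=C(C(=O)OC)[C@H]1CC2=C(C)[C@@H](OC(=O)CC)CC[C@]2(C)C[C@H]1OC(C)=O | target

Total step count: 18.
Longest linear sequence: 16 steps (from 1 through steps 1–3 and 6–18).

Steps most likely to fail

Step 18. The C10 cation may shed a proton back into the ten-membered ring (alkene migration or E/Z scrambling) faster than the ester-deactivated 4,5-alkene captures it, and long acid contact may ionise the allylic C3 propanoate. The fallback sets out from 26 and replaces the proton by divalent mercury as the electrophile. Hg(OCOCF3)2 with 2,6-di-tert-butylpyridine in CH2Cl2 at −20 °C binds the 1(10)-alkene reversibly and without alkene migration, and should trigger the same C5–C10 closure and H5 loss in a buffered medium. Exchange with aqueous NaCl gives the organomercurial methyl 8β-acetoxy-1β-(chloromercurio)-3β-propanoyloxyeudesma-4,11(13)-dien-12-oate F1. Reductive demercuration with NaBH4 (THF–aq. NaOH, 0 °C, dilute) comes back to the route at 28.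

Step 16. The chain may close through the mirror-image fold (poor facial selectivity with respect to C3), which would give the 7S,8S pair, and intermolecular coupling may compete with closure of the strained ring. The fallback sets out from 23 and comes back at 25 by replacing substrate control with catalyst control. The ring closure is run as a catalytic asymmetric Nozaki–Hiyama allylation with CrCl2 (cat.), a chiral carbazole bis(oxazoline) ligand, Mn powder as reductant and Cp2ZrCl2 as turnover agent. The ligand then fixes the aldehyde face, while the 7,8-syn relationship still follows from the allylchromium geometry. This makes no new compound (F0).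

Step 12. During the slow amine-catalysed reaction the β,γ-alkene of aldehyde 18 may migrate into conjugation and the aldehyde may undergo self-aldol condensation. The fallback sets out from 18 and builds the same adduct by aldol addition and selenoxide elimination. The lithium enolate of methyl 2-(phenylselanyl)propanoate (LDA, THF, −78 °C) is added to 18 to give methyl (5E,7S,9E)-12-[(tert-butyldimethylsilyl)oxy]-3-hydroxy-2,6,10-trimethyl-2-(phenylselanyl)-7-(propanoyloxy)dodeca-5,9-dienoate F2. Oxidation with H2O2 (pyridine, CH2Cl2, 0 °C) should cause selenoxide syn-elimination toward the methyl group and comes back to the route at 20.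

Further compounds
F1 | step 18 | methyl 8β-acetoxy-1β-(chloromercurio)-3β-propanoyloxyeudesma-4,11(13)-dien-12-oate | C=C(C(=O)OC)[C@H]1CC2=C(C)[C@@H](OC(=O)CC)C[C@@H]([Hg]Cl)[C@]2(C)C[C@H]1OC(C)=O
F0 | step 16 | none | none
F2 | step 12 | methyl (5E,7S,9E)-12-[(tert-butyldimethylsilyl)oxy]-3-hydroxy-2,6,10-trimethyl-2-(phenylselanyl)-7-(propanoyloxy)dodeca-5,9-dienoate | CC(C)(C)[Si](C)(C)OCC/C(C)=C/C[C@H](OC(=O)CC)/C(C)=C/CC(O)C(C)([Se]c1ccccc1)C(=O)OC
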